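In this closed, stirred, isothermal vessel, Ry binds Vo reversibly to RyVo, Vy converts RyVo to VyRyVo, VyRyVo releases Vo and Ty, and Vo turns Ty into Gy. Vy, the limiting reagent, is charged at half of Ry.

| flask | Ry | Vy | Vo | remark | time |
|---|---|---|---|---|---|
| spring | 0.10 M | 0.050 M | 0.48 mM | run made earlier |  |
| noon | 0.10 M | 0.050 M | 1.1 mM | run made earlier |  |
| gamma | 0.10 M | 0.0500 M | 0.25 mM |  | 2.0 min |
| eta | 0.10 M | 0.0500 M | 0.50 mM |  | 2.0 min |
| theta | 0.10 M | 0.0500 M | 1.0 mM |  | 2.0 min |

| run | time / s | Ty / % |
|---|---|---|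
| spring | 25.0 | 10 |
| spring | 50.0 | 18 |
| spring | 80.0 | 26 |
| spring | 90.0 | 27 |
| spring | 120 | 34 |
| noon | 10.0 | 10 |
| noon | 20.0 | 20 |
| noon | 30.0 | 19 |
| noon | 60.0 | 36 |
| noon | 120 | 30 |

(scatter of a reading: 1.5 percentage points)

- steps thought possible: Ry + Vo <-> RyVo; Vy + RyVo -> VyRyVo; VyRyVo -> Vo + Ty; Vo + Ty -> Vo + Gy
- "hardly changes" means that all values lie within two and a half points (for a concentration: within two and a half percent of the largest)

- amount of Ty at the end, in percent of the Ry charged for gamma, eta, theta, in this order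
- how the row runs (falls all the way / hardly changes / rises all the way / rises, then falls / falls, then rises)

Each step carries one catalyst form, so with Ry and Vy charges fixed and catalyst shares that follow the flask's progress, changing the Vo charge should act as a change in the speed of the clock. Multiply a flask's time by its Vo charge over spring's. Gamma then ends at 62.5 s of spring-clock time, eta at 125 s and theta at 250 s.

Test it first: noon's first reading falls at 22.9 s on this clock and shows 10% Ty, and spring shows 10% at 25.0 s. Noon's last two readings stand at 138 s and 275 s.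

You fit nothing; draw straight lines between neighbouring readings. These give Ty of 21.3%, 34.6% and 31.1%, each a reading with its scatter, so the row rises, then falls.

The forecast, slightly apart from yours at eta and theta, gives 21%, 34% and 32%, rises, then falls, “though the last step is uncertain”.

The flasks give 21.1%, 33.9% and 31.0%: rises, then falls.

    Ry + Vo ⇌ RyVo (K = 24.0 M⁻¹, k = 21.0 M⁻¹ s⁻¹)
    Vy + RyVo → VyRyVo (k = 290 M⁻¹ s⁻¹)
    VyRyVo → Vo + Ty (k = 1.60 s⁻¹)
    Vo + Ty → Vo + Gy (k = 12.0 M⁻¹ s⁻¹)

Gamma's end at 62.5 s matches eta's midpoint on the spring clock, 62.5 s: gamma after 2.00 min holds Ty 21.1% and Vy 53.9%, and eta after 1.00 min holds Ty 21.0% and Vy 53.8%. Theta after 1.00 min repeats eta's end, with Ty 33.8% against 33.9%. Up to then, VyRyVo fed Ty in theta while Vy fell to 18.0% of its charge. In theta, Gy stood at 6.90% after 1.00 min. After 2.00 min, theta held Vy at 0.0121%, Ty at 31.0% and Gy at 19.0%.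

The data were computed for substances that don't exist.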